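Carotenoid numbering: ring C1 (CMe2), C2 (CH2), C3 and C4 (CHOH), C5 (=C–CH3), C6 (=C–C7≡C8). The target is C2-symmetric, (3S,4S,3'S,4'S), with trans diols and an all-E chain, so one C15 end group serves twice.
Cuts: C11=C12 and C11'=C12' (two-fold Wittig, 2 × C15 + C10), then in the ring C1–C2 and C3–C4 at once, then C6–C7 (Sonogashira) and C4–C5 (bromoformylation).
Enabling feature: the six-membered ring holds one double bond, C5=C6, exactly opposite the C2–C3 edge. This is the retron of a [4+2] cycloaddition of the diene C4=C5–C6=C1 (donor oxygen on C4, slim linear alkyne on C6) with a two-carbon acrylate, whose carboxyl group activates the dienophile and later makes way for the C3 hydroxyl.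
Forward: an acyclic C13 dienyne is made in three steps. The ring arises in step 4 together with quaternary C1 and the tetrasubstituted C5=C6. The carboxyl helper is exchanged for OH in steps 5–7, and the chain is joined last.
Stereochemistry: C4 comes from a chiral oxazaborolidinium catalyst, relayed through the endo rule. C3 is reset trans to C4–OTBS by radical borylation and retentive oxidation. E-C9=C10 comes from the commercial enynol, and E-C11=C12 from the Wittig step plus mild thermal relaxation.

Key step: step 4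

Assumption 1: 2, 3, 5 and 6 are E/Z mixtures at the future C5–C6 bond. Their SMILES leave it open because this bond is single in diene 7, where both isomers converge.
Assumption 2: the sense of induction in step 4 is taken from the known course of acrylate cycloadditions with this catalyst class (S catalyst and butadiene give the R cyclohex-3-enecarboxylate), so the S catalyst is used. If the opposite face reacts, the R catalyst is taken instead.

Step 1
Reactants: 1 2-methylpentan-3-one
Product: 3 3-bromo-2,4-dimethylpent-2-enal (E/Z mixture), via bromovinyl iminium bromide 2 (not isolated)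
Conditions: PBr3 (2.5 equiv), DMF (3 equiv), CHCl3, 0 → 60 °C; then H2O, 0 °C
Reagents that add atoms: N,N-dimethylformamide CN(C)C=O; phosphorus tribromide BrP(Br)Br; water O
Why: Vilsmeier–Haack–Arnold bromoformylation, in which only the CH2 flank of the ketone can end in a conjugated β-bromo enal, so C4–C5 forms regioselectively and both olefin isomers are usable.

Step 2
Reactants: 3 3-bromo-2,4-dimethylpent-2-enal; 4 (2E)-3-methylpent-2-en-4-yn-1-ol
Product: 5 (6E)-8-hydroxy-2,6-dimethyl-3-(propan-2-yl)octa-2,6-dien-4-ynal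
Conditions: PdCl2(PPh3)2 (3 mol%), CuI (5 mol%), Et3N (3 equiv), THF, rt
Reagents that add atoms: none
Why: Sonogashira coupling of an activated β-bromo enal with a terminal alkyne runs at room temperature, tolerates the free alcohol and the aldehyde, forms C6–C7 and keeps the E geometry of C9=C10 brought in by 4.

Step 3
Reactants: 5 (6E)-8-hydroxy-2,6-dimethyl-3-(propan-2-yl)octa-2,6-dien-4-ynal
Product: 7 (1E,6E)-1,8-bis(TBSO)-2,6-dimethyl-3-(propan-2-ylidene)octa-1,6-dien-4-yne, via O-silyl enynal 6 (not isolated)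
Conditions: TBSOTf (2.4 equiv), Et3N (4 equiv), CH2Cl2, −78 °C → rt
Reagents that add atoms: tert-butyldimethylsilyl trifluoromethanesulfonate CC(C)(C)[Si](C)(C)OS(=O)(=O)C(F)(F)F
Why: Soft enolisation with silyl triflate and amine, in which O-silylation of the aldehyde acidifies the only γ-hydrogen (the isopropyl methine) and its loss gives the dienol silyl ether, E at C4=C5 because the s-trans enal conformer reacts, while the primary alcohol is silylated in the same flask.

Step 4
Reactants: 7 (1E,6E)-1,8-bis(TBSO)-2,6-dimethyl-3-(propan-2-ylidene)octa-1,6-dien-4-yne; 8 2,2,2-trifluoroethyl prop-2-enoate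
Product: 9 2,2,2-trifluoroethyl (1R,2R)-2-(TBSO)-4-[(3E)-5-(TBSO)-3-methylpent-3-en-1-yn-1-yl]-3,5,5-trimethylcyclohex-3-ene-1-carboxylate (3,4-cis in carotenoid numbering)
Conditions: (S)-3,3-diphenyl-1-(2-methylphenyl)tetrahydro-1H,3H-pyrrolo[1,2-c][1,3,2]oxazaborole (20 mol%), Tf2NH (18 mol%), 8 (3 equiv), CH2Cl2, −40 → 0 °C
Reagents that add atoms: none
Why: Concerted but asynchronous normal-electron-demand [4+2] cycloaddition, the closest known type being the catalytic enantioselective Diels–Alder reaction of silyloxy dienes with acrylates under a cationic oxazaborolidine Lewis acid, with the acrylate carbonyl bound to boron and the C1–C2 bond running ahead of C3–C4. The six-membered carbocycle closes intermolecularly in the suprafacial [π4s+π2s] mode, which makes C1–C2 and C3–C4 together and leaves the new double bond at C5=C6, so quaternary C1 and the tetrasubstituted enyne olefin arise at once. Regiochemistry follows the ortho rule, since the C4 silyloxy group puts the largest HOMO coefficient on C1, which bonds to the unsubstituted acrylate CH2 (also the only sterically workable pairing at the CMe2 terminus), and the ester carbon ends next to C4. C3 is fixed by the catalyst, whose aryl groups shield one face of the bound acrylate, and C4 follows from C3 through the endo transition state of the (1E)-silyloxy diene, which gives the 3,4-cis adduct. The s-cis form is within reach because the C5 and C6 substituents remove the usual s-trans preference and the C6 substituent is a rod-like alkyne, and thermal cycloadditions of 1,1-dimethyl-2,3-disubstituted dienes with activated acrylic dienophiles are the closest substrate precedent. The step needs selectivity over the side-chain enyne and over Mukaiyama–Michael silyl transfer, which the much higher HOMO of the silyloxy diene, a slight deficit of Tf2NH and low temperature should secure.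

Step 5
Reactants: 9 trifluoroethyl ester adduct
Product: 10 (1R,2R)-2-(TBSO)-4-[(3E)-5-(TBSO)-3-methylpent-3-en-1-yn-1-yl]-3,5,5-trimethylcyclohex-3-ene-1-carboxylic acid
Conditions: LiOH (2 equiv), THF/H2O, 0 °C; then 1 M HCl to pH 4, 0 °C
Reagents that add atoms: lithium hydroxide [Li+].[OH-]
Why: Saponification of the activated trifluoroethyl ester proceeds at 0 °C, where the silyl ethers survive and β-elimination is slow, and any epimerisation at C3 is harmless because C3 is reset in step 7.

Step 6
Reactants: 10 cyclohexenecarboxylic acid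
Product: 11 1,3-dioxoisoindolin-2-yl ester of 10
Conditions: N-hydroxyphthalimide (1.1 equiv), DIC (1.1 equiv), DMAP (10 mol%), CH2Cl2, rt
Reagents that add atoms: N-hydroxyphthalimide O=C1c2ccccc2C(=O)N1O
Why: Steglich-type carbodiimide esterification turns the acid into a redox-active N-acyloxyphthalimide without touching C4 or the silyl ethers.

Step 7
Reactants: 11 redox-active ester
Product: 13 (1S,2S)-2-(TBSO)-4-[(3E)-5-(TBSO)-3-methylpent-3-en-1-yn-1-yl]-3,5,5-trimethylcyclohex-3-en-1-ol (3,4-trans), via catechol boronate 12 (not isolated)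
Conditions: B2cat2 (1.3 equiv), DMAc, 450 nm LED, rt; then 30% H2O2, 2 M NaOH, THF, 0 °C
Reagents that add atoms: bis(catecholato)diboron c1ccc2c(c1)OB(O2)B1Oc2ccccc2O1; hydrogen peroxide OO
Why: Photoinduced decarboxylative borylation of a redox-active ester followed by stereoretentive C–B oxidation, in which the planar C3 radical should be captured by the bulky diboron–amide adduct on the face anti to the neighbouring C4–OTBS group (the ring can place the axial C1 methyl on the same blocked face), setting the 3,4-trans (3S) configuration.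

Step 8
Reactants: 13 trans alcohol
Product: 14 tris-TBS ether of the C15 (3S,4S)-enyne triol
Conditions: TBSOTf (1.3 equiv), 2,6-lutidine (2 equiv), CH2Cl2, 0 °C
Reagents that add atoms: tert-butyldimethylsilyl trifluoromethanesulfonate CC(C)(C)[Si](C)(C)OS(=O)(=O)C(F)(F)F
Why: Silyl triflate and lutidine silylate the hindered secondary C3 alcohol under non-ionising conditions that leave the allylic C4–O bond intact.

Step 9
Reactants: 14 tris-TBS ether
Product: 15 (2E)-5-[(3S,4S)-3,4-bis(TBSO)-2,6,6-trimethylcyclohex-1-en-1-yl]-3-methylpent-2-en-4-yn-1-ol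
Conditions: HF·pyridine, pyridine, THF, 0 °C
Reagents that add atoms: none
Why: Buffered fluoride desilylation differentiates by steric rate, so the unhindered primary allylic silyl ether should be cleaved well before the two flanked secondary ones.

Step 10
Reactants: 15 primary allylic alcohol
Product: 17 C15 triphenylphosphonium bromide, via allylic bromide 16 (not isolated)
Conditions: CBr4 (1.1 equiv), PPh3 (1.15 equiv), CH2Cl2, −20 °C; then PPh3 (1.2 equiv), rt
Reagents that add atoms: carbon tetrabromide BrC(Br)(Br)Br; triphenylphosphine c1ccc(cc1)P(c1ccccc1)c1ccccc1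
Why: Appel bromination at the primary allylic carbon followed by SN2 quaternisation of PPh3 is acid-free, so C4–OTBS is not ionised and E-C9=C10 is kept.

Step 11
Reactants: 17 C15 triphenylphosphonium bromide (2.2 equiv); 18 (2E,4E,6E)-2,7-dimethylocta-2,4,6-trienedial
Product: 21 tetrakis-TBS ether of the target (all-E), via phosphorus ylide 19 (not isolated), via C25 apo-aldehyde 20 (not isolated)
Conditions: NaOMe (2.5 equiv), CH2Cl2/MeOH, 0 °C → rt, dark, Ar; then heptane, 60 °C
Reagents that add atoms: none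
Why: Two-fold Wittig olefination of the symmetrical C10 dialdehyde with the semi-stabilised allylic ylide (the classical C15 + C10 + C15 carotenoid assembly) forms C11=C12 and C11'=C12', and the sterically hindered 11Z isomers (C10–H against C13–CH3) should relax to E on brief warming in the dark without touching E-C9=C10 or the protected stereocentres.

Step 12
Reactants: 21 tetrakis-TBS ether
Product: 22 (3S,4S,3'S,4'S)-7,8,7',8'-tetradehydro-β,β-carotene-3,4,3',4'-tetrol
Conditions: TBAF (8 equiv), AcOH (8 equiv), THF, rt, dark, Ar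
Reagents that add atoms: none
Why: Buffered fluoride-mediated desilylation breaks only Si–O bonds, so the four carbinol centres keep their configuration and the acid-labile allylic C4 alcohols and the polyene are spared.

Compound list
1 | 2-methylpentan-3-one | CCC(=O)C(C)C | starting material
2 | N-(3-bromo-2,4-dimethylpent-2-en-1-ylidene)-N-methylmethanaminium bromide (E/Z mixture) | C[N+](C)=CC(C)=C(Br)C(C)C.[Br-] | intermediate
3 | 3-bromo-2,4-dimethylpent-2-enal (E/Z mixture) | O=CC(C)=C(Br)C(C)C | intermediate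
4 | (2E)-3-methylpent-2-en-4-yn-1-ol | C#C/C(C)=C/CO | starting material
5 | (6E)-8-hydroxy-2,6-dimethyl-3-(propan-2-yl)octa-2,6-dien-4-ynal (E/Z mixture at C2=C3) | O=CC(C)=C(C(C)C)C#C/C(C)=C/CO | intermediate
6 | (6E)-8-[(tert-butyldimethylsilyl)oxy]-2,6-dimethyl-3-(propan-2-yl)octa-2,6-dien-4-ynal (E/Z mixture at C2=C3) | O=CC(C)=C(C(C)C)C#C/C(C)=C/CO[Si](C)(C)C(C)(C)C | intermediate
7 | (1E,6E)-1,8-bis[(tert-butyldimethylsilyl)oxy]-2,6-dimethyl-3-(propan-2-ylidene)octa-1,6-dien-4-yne | CC(C)=C(C#C/C(C)=C/CO[Si](C)(C)C(C)(C)C)/C(C)=C/O[Si](C)(C)C(C)(C)C | intermediate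
8 | 2,2,2-trifluoroethyl prop-2-enoate | C=CC(=O)OCC(F)(F)F | starting material
9 | 2,2,2-trifluoroethyl (1R,2R)-2-[(tert-butyldimethylsilyl)oxy]-4-[(3E)-5-[(tert-butyldimethylsilyl)oxy]-3-methylpent-3-en-1-yn-1-yl]-3,5,5-trimethylcyclohex-3-ene-1-carboxylate (ester cis to OTBS) | CC1=C(C#C/C(C)=C/CO[Si](C)(C)C(C)(C)C)C(C)(C)C[C@@H](C(=O)OCC(F)(F)F)[C@H]1O[Si](C)(C)C(C)(C)C | intermediate
10 | (1R,2R)-2-[(tert-butyldimethylsilyl)oxy]-4-[(3E)-5-[(tert-butyldimethylsilyl)oxy]-3-methylpent-3-en-1-yn-1-yl]-3,5,5-trimethylcyclohex-3-ene-1-carboxylic acid | CC1=C(C#C/C(C)=C/CO[Si](C)(C)C(C)(C)C)C(C)(C)C[C@@H](C(=O)O)[C@H]1O[Si](C)(C)C(C)(C)C | intermediate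
11 | 1,3-dioxoisoindolin-2-yl (1R,2R)-2-[(tert-butyldimethylsilyl)oxy]-4-[(3E)-5-[(tert-butyldimethylsilyl)oxy]-3-methylpent-3-en-1-yn-1-yl]-3,5,5-trimethylcyclohex-3-ene-1-carboxylate | CC1=C(C#C/C(C)=C/CO[Si](C)(C)C(C)(C)C)C(C)(C)C[C@@H](C(=O)ON2C(=O)c3ccccc3C2=O)[C@H]1O[Si](C)(C)C(C)(C)C | intermediate
12 | 2-[(1S,2R)-2-[(tert-butyldimethylsilyl)oxy]-4-[(3E)-5-[(tert-butyldimethylsilyl)oxy]-3-methylpent-3-en-1-yn-1-yl]-3,5,5-trimethylcyclohex-3-en-1-yl]-1,3,2-benzodioxaborole (boron trans to OTBS) | CC1=C(C#C/C(C)=C/CO[Si](C)(C)C(C)(C)C)C(C)(C)C[C@H](B2Oc3ccccc3O2)[C@H]1O[Si](C)(C)C(C)(C)C | intermediate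
13 | (1S,2S)-2-[(tert-butyldimethylsilyl)oxy]-4-[(3E)-5-[(tert-butyldimethylsilyl)oxy]-3-methylpent-3-en-1-yn-1-yl]-3,5,5-trimethylcyclohex-3-en-1-ol (OH trans to OTBS) | CC1=C(C#C/C(C)=C/CO[Si](C)(C)C(C)(C)C)C(C)(C)C[C@H](O)[C@H]1O[Si](C)(C)C(C)(C)C | intermediate
14 | (3S,4S)-3,4-bis[(tert-butyldimethylsilyl)oxy]-1-[(3E)-5-[(tert-butyldimethylsilyl)oxy]-3-methylpent-3-en-1-yn-1-yl]-2,6,6-trimethylcyclohex-1-ene | CC1=C(C#C/C(C)=C/CO[Si](C)(C)C(C)(C)C)C(C)(C)C[C@H](O[Si](C)(C)C(C)(C)C)[C@H]1O[Si](C)(C)C(C)(C)C | intermediate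
15 | (2E)-5-[(3S,4S)-3,4-bis[(tert-butyldimethylsilyl)oxy]-2,6,6-trimethylcyclohex-1-en-1-yl]-3-methylpent-2-en-4-yn-1-ol | CC1=C(C#C/C(C)=C/CO)C(C)(C)C[C@H](O[Si](C)(C)C(C)(C)C)[C@H]1O[Si](C)(C)C(C)(C)C | intermediate
16 | (3S,4S)-1-[(3E)-5-bromo-3-methylpent-3-en-1-yn-1-yl]-3,4-bis[(tert-butyldimethylsilyl)oxy]-2,6,6-trimethylcyclohex-1-ene | CC1=C(C#C/C(C)=C/CBr)C(C)(C)C[C@H](O[Si](C)(C)C(C)(C)C)[C@H]1O[Si](C)(C)C(C)(C)C | intermediate
17 | [(2E)-5-[(3S,4S)-3,4-bis[(tert-butyldimethylsilyl)oxy]-2,6,6-trimethylcyclohex-1-en-1-yl]-3-methylpent-2-en-4-yn-1-yl]triphenylphosphonium bromide | CC1=C(C#C/C(C)=C/C[P+](c2ccccc2)(c2ccccc2)c2ccccc2)C(C)(C)C[C@H](O[Si](C)(C)C(C)(C)C)[C@H]1O[Si](C)(C)C(C)(C)C.[Br-] | intermediate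
18 | (2E,4E,6E)-2,7-dimethylocta-2,4,6-trienedial | O=C/C(C)=C/C=C/C=C(C)/C=O | starting material
19 | ylide of 17, [(2E)-5-[(3S,4S)-3,4-bis[(tert-butyldimethylsilyl)oxy]-2,6,6-trimethylcyclohex-1-en-1-yl]-3-methylpent-2-en-4-yn-1-ylidene]triphenylphosphorane | CC1=C(C#C/C(C)=C/C=P(c2ccccc2)(c2ccccc2)c2ccccc2)C(C)(C)C[C@H](O[Si](C)(C)C(C)(C)C)[C@H]1O[Si](C)(C)C(C)(C)C | intermediate
20 | (3S,4S)-3,4-bis[(tert-butyldimethylsilyl)oxy]-7,8-didehydro-12'-apo-β-caroten-12'-al (all-E) | CC1=C(C#C/C(C)=C/C=C/C(C)=C/C=C/C=C(C)/C=O)C(C)(C)C[C@H](O[Si](C)(C)C(C)(C)C)[C@H]1O[Si](C)(C)C(C)(C)C | intermediate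
21 | (3S,4S,3'S,4'S)-3,4,3',4'-tetrakis[(tert-butyldimethylsilyl)oxy]-7,8,7',8'-tetradehydro-β,β-carotene (all-E) | CC1=C(C#C/C(C)=C/C=C/C(C)=C/C=C/C=C(C)/C=C/C=C(\C)C#CC2=C(C)[C@H](O[Si](C)(C)C(C)(C)C)[C@@H](O[Si](C)(C)C(C)(C)C)CC2(C)C)C(C)(C)C[C@H](O[Si](C)(C)C(C)(C)C)[C@H]1O[Si](C)(C)C(C)(C)C | intermediate
22 | (3S,4S,3'S,4'S)-7,8,7',8'-tetradehydro-β,β-carotene-3,4,3',4'-tetrol (all-E) | CC1=C(C#C/C(C)=C/C=C/C(C)=C/C=C/C=C(C)/C=C/C=C(\C)C#CC2=C(C)[C@H](O)[C@@H](O)CC2(C)C)C(C)(C)C[C@H](O)[C@H]1O | target

Total step count: 12. Longest linear sequence: 12 steps (1 → 22); 4, 8 and 18 are bought.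

Steps most likely to fail

Step 4. The cycloaddition may be sluggish at the congested CMe2 terminus. Silyl transfer from the diene to the triflimide may start an achiral silylium-catalysed background reaction, which would erode facial selectivity. Any exo addition would pair the catalyst-fixed C3 with the opposite C4 configuration, so that diastereomer would have to be removed at the stage of 9.
The fallback uses auxiliary control instead of catalyst control. It sets out from 7, which is combined with commercial (4S)-3-acryloyl-4-benzyl-1,3-oxazolidin-2-one and Et2AlCl in CH2Cl2 at −78 °C. The chelated acyl oxazolidinone should be attacked on the face remote from the benzyl group to give the endo N-acyl oxazolidinone adduct F1, which can be freed from minor diastereomers by chromatography or crystallisation. LiOH/H2O2 in THF/H2O at 0 °C removes the auxiliary and brings the material back to the route at acid 10.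

Step 3. Removal of the hindered isopropyl methine proton may be slow. The product may hydrolyse back to the enal, and the C4=C5 geometry may scramble.
The fallback replaces kinetic soft enolisation by equilibrating enol esterification and an ester-to-silyl exchange. It sets out from 5, which is silylated with TBSCl and imidazole in DMF to give 6, isolated here. Heating 6 with Ac2O, Et3N and DMAP at 80 °C should give the (1E)-dienyl acetate F2 under thermodynamic control. MeLi (2 equiv) in THF at −20 °C cleaves the acetate to the lithium dienolate F3, which is trapped on oxygen with TBSCl in THF/HMPA and returns to the route at 7.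

Step 7. Capture of the C3 radical may show poor facial selectivity, and simple reduction of the radical may compete.
The fallback relies on a stereospecific SN2 inversion instead of radical face selection. It sets out from 11, which is carried through the same borylation and oxidation without regard to selectivity. The 3,4-cis alcohol F4 is then separated from 13 by chromatography. A Mitsunobu reaction of F4 with 4-nitrobenzoic acid, DIAD and PPh3 in toluene at 0 °C → rt inverts C3 cleanly to the 3,4-trans 4-nitrobenzoate F5. K2CO3 in MeOH at 0 °C then releases the alcohol, which rejoins the route at 13.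

Further compounds
F1 | step 4 | (4S)-4-benzyl-3-{[(1R,2R)-2-[(tert-butyldimethylsilyl)oxy]-4-[(3E)-5-[(tert-butyldimethylsilyl)oxy]-3-methylpent-3-en-1-yn-1-yl]-3,5,5-trimethylcyclohex-3-en-1-yl]carbonyl}-1,3-oxazolidin-2-one | CC1=C(C#C/C(C)=C/CO[Si](C)(C)C(C)(C)C)C(C)(C)C[C@@H](C(=O)N2[C@@H](Cc3ccccc3)COC2=O)[C@H]1O[Si](C)(C)C(C)(C)C
F2 | step 3 | (1E,6E)-8-[(tert-butyldimethylsilyl)oxy]-2,6-dimethyl-3-(propan-2-ylidene)octa-1,6-dien-4-yn-1-yl acetate | CC(C)=C(C#C/C(C)=C/CO[Si](C)(C)C(C)(C)C)/C(C)=C/OC(C)=O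
F3 | step 3 | lithium (1E,6E)-8-[(tert-butyldimethylsilyl)oxy]-2,6-dimethyl-3-(propan-2-ylidene)octa-1,6-dien-4-yn-1-olate | CC(C)=C(C#C/C(C)=C/CO[Si](C)(C)C(C)(C)C)/C(C)=C/[O-].[Li+]
F4 | step 7 | (1R,2S)-2-[(tert-butyldimethylsilyl)oxy]-4-[(3E)-5-[(tert-butyldimethylsilyl)oxy]-3-methylpent-3-en-1-yn-1-yl]-3,5,5-trimethylcyclohex-3-en-1-ol (OH cis to OTBS) | CC1=C(C#C/C(C)=C/CO[Si](C)(C)C(C)(C)C)C(C)(C)C[C@@H](O)[C@H]1O[Si](C)(C)C(C)(C)C
F5 | step 7 | (1S,2S)-2-[(tert-butyldimethylsilyl)oxy]-4-[(3E)-5-[(tert-butyldimethylsilyl)oxy]-3-methylpent-3-en-1-yn-1-yl]-3,5,5-trimethylcyclohex-3-en-1-yl 4-nitrobenzoate | CC1=C(C#C/C(C)=C/CO[Si](C)(C)C(C)(C)C)C(C)(C)C[C@H](OC(=O)c2ccc(cc2)[N+](=O)[O-])[C@H]1O[Si](C)(C)C(C)(C)C
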